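**Plan**

- Retrosynthesis cuts, in this order: the C3 acetate and the C11–O aryl ether (isofraxidin); the C9–C11 bond; the C3–C4 bond of ring A; and finally C10–C1 and C10–C15, which leaves (R)-carvone as ring B.
- Forward: the C15 methyl and a C1–C3 chain are attached to carvone at the future C10, ring A closes by C3–C4 bond formation, C11 is transferred onto C9 from a C7 oxygen, and the coumarin is joined before the final protecting-group exchange.
- Enabling feature: ring B of the target (C5–C10, with the C8 methyl, the C7=C8 alkene and the C5 stereocentre) is carvone itself. Carvone's isopropenyl carbon is C4, lacking only one hydrogen atom and one bond to the oxygenated C3.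
- Stereochemistry: C5 comes from (R)-carvone; C10 from enolate alkylation anti to the isopropenyl group; C3 from the chair of the radical ring closure; C9 from an α-face epoxidation relayed through the 7α-alcohol by a suprafacial [2,3]-shift.

Key step: step 4

Remark: drimane numbering is used for the bicyclic compounds (ring A = C1–C5, C10; ring B = C5–C10; C11 on C9, C12 on C8, C13/C14 on C4, C15 on C10; β is the face of the C10 methyl), and carvone numbering for the monocyclic ones.
Remark: conjugate bases formed in situ (enolates, alkoxides) are not numbered, and tributyl(iodomethyl)stannane is taken as a purchased reagent.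

**Route**

Step 1
Reactants: 1 (R)-carvone
Product: 2 (5R,6S)-6-methylcarvone (methyl trans to isopropenyl; any 6-epimer is carried along)
Conditions: LDA, THF, −78 °C; MeI, −78 → 0 °C
Reagents that add atoms: iodomethane, CI
Why: Kinetic α′-deprotonation gives the cross-conjugated lithium dienolate, which is C-methylated at C6 (enolate alkylation) mainly anti to the C5 isopropenyl group; the C6 configuration is erased again in step 2, so both epimers converge.

Step 2
Reactants: 2 (5R,6S)-6-methylcarvone; 3 allyl bromide
Product: 4 (5S,6S)-6-allyl-6-methylcarvone (allyl trans to isopropenyl)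
Conditions: LDA, THF, −78 → −20 °C; 3, DMPU, −78 °C → rt
Reagents that add atoms: none
Why: A second α′-enolate alkylation, in which the planar C6 enolate is attacked by the allylic halide on the face opposite the neighbouring isopropenyl group, sets the quaternary centre (future C10) with the three-carbon chain trans and the methyl cis to isopropenyl.

Step 3
Reactants: 4 (5S,6S)-6-allyl-6-methylcarvone
Product: 5 3-[(1S,6S)-1,3-dimethyl-2-oxo-6-(prop-1-en-2-yl)cyclohex-3-en-1-yl]propanal
Conditions: PdCl2(PhCN)2 (cat.), CuCl2·2H2O (cat.), AgNO2 (cat.), O2 (1 atm), t-BuOH/MeNO2 15:1, rt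
Reagents that add atoms: dioxygen, O=O
Why: The nitrite-modified, aldehyde-selective (anti-Markovnikov) Wacker oxidation is suited to a monosubstituted allyl group on a quaternary carbon next to a ketone, whereas the 1,1-disubstituted isopropenyl group and the trisubstituted enone alkene are poor Wacker substrates; no stereocentre is touched.

Step 4
Reactants: 5 3-[(1S,6S)-1,3-dimethyl-2-oxo-6-(prop-1-en-2-yl)cyclohex-3-en-1-yl]propanal
Product: 6 3β-hydroxy-11-nor-drim-7-en-9-one [(4aS,6S,8aS)-6-hydroxy-2,5,5,8a-tetramethyl-4a,5,6,7,8,8a-hexahydronaphthalen-1(4H)-one]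
Conditions: Fe(acac)3 (30 mol%), PhSiH3 (2.5 equiv), EtOH (0.02 M), Ar, 60 °C
Reagents that add atoms: none
Why: Fe(acac)3 and PhSiH3 in ethanol form an iron hydride that hands a hydrogen atom to the CH2 end of the isopropenyl group, so the methylene becomes the second C4 methyl and C4 a nucleophilic tertiary radical, which adds to the aldehyde carbon C3; the alkoxy radical is reduced by Fe(II) and protonated by ethanol, returning Fe(III). The closest known reaction type is the iron-hydride HAT-initiated reductive radical cyclization of alkene-tethered ketones, together with the HAT-mediated radical addition of alkenes to aldehydes. Ring A closes 6-exo-trig onto the C=O carbon through a chair whose C5 and C10 substituents are already fixed, so the new ring is trans-fused without either centre being touched. The one new stereocentre, C3, is set in that chair with the carbonyl oxygen pseudo-equatorial (no 1,3-diaxial contact with the axial hydrogens at C1 and C5), and since addition to C=O is reversible the more stable equatorial alkoxy radical should be the one that is reduced, giving the 3β-alcohol. The step needs HAT at the isopropenyl group and not at the enone, and ring closure ahead of simple reduction: the electron-rich 1,1-disubstituted alkene is the better hydrogen-atom acceptor, the electron-poor trisubstituted enone is not, and from C4 the enone could only be reached through a four-membered ring (C7, C9) or a polarity-mismatched attack at C8. Working dilute and under argon keeps intermolecular Giese addition to the enone and oxygen trapping in check.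

Step 5
Reactants: 6 3β-hydroxy-11-nor-drim-7-en-9-one
Product: 7 3β-(tert-butyldimethylsilyloxy)-11-nor-drim-7-en-9-one
Conditions: TBSOTf, 2,6-lutidine, CH2Cl2, −78 → 0 °C
Reagents that add atoms: tert-butyldimethylsilyl trifluoromethanesulfonate, CC(C)(C)[Si](C)(C)OS(=O)(=O)C(F)(F)F
Why: O-Silylation with the silyl triflate is reactive enough for the hindered equatorial C3 alcohol beside the gem-dimethyl group, keeps the C3 configuration, and gives an ether that withstands alkaline peroxide, hydrazine, KH and n-BuLi.

Step 6
Reactants: 7 3β-(tert-butyldimethylsilyloxy)-11-nor-drim-7-en-9-one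
Product: 8 7α,8α-epoxy-3β-(tert-butyldimethylsilyloxy)-11-nor-driman-9-one
Conditions: 30% H2O2, NaOH (cat.), MeOH/THF, 0 °C → rt
Reagents that add atoms: hydrogen peroxide, OO
Why: In this Weitz–Scheffer nucleophilic epoxidation the hydroperoxide anion adds to C7 axially (antiparallel) on the α face of the half-chair enone, the side of the axial C5 hydrogen, and the enolate closes onto oxygen, so the 7α,8α-epoxide is expected.

Step 7
Reactants: 8 7α,8α-epoxy-3β-(tert-butyldimethylsilyloxy)-11-nor-driman-9-one
Product: 10 3β-(tert-butyldimethylsilyloxy)-11-nor-drim-8-en-7α-ol, via epoxy hydrazone 9 (not isolated)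
Conditions: N2H4·H2O, AcOH (cat.), MeOH, 0 °C → rt
Reagents that add atoms: hydrazine, NN (its nitrogen is carried only by intermediate 9 and is lost as N2 on the way to 10)
Why: In the Wharton transposition the C9 hydrazone opens the epoxide to an alkenyl diazene that loses N2, placing the alkene at C8=C9 while the C7–O bond is never broken, so the α configuration of the epoxide becomes that of the 7α-allylic alcohol.

Step 8
Reactants: 10 3β-(tert-butyldimethylsilyloxy)-11-nor-drim-8-en-7α-ol
Product: 11 7α-[(tributylstannyl)methoxy]-3β-(tert-butyldimethylsilyloxy)-11-nor-drim-8-ene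
Conditions: KH, THF, 0 °C; Bu3SnCH2I, 18-crown-6 (cat.), 0 °C → rt
Reagents that add atoms: tributyl(iodomethyl)stannane, CCCC[Sn](CCCC)(CCCC)CI
Why: Williamson etherification of the potassium alkoxide with the reactive α-stannyl iodide occurs at oxygen, so C7 keeps its configuration.

Step 9
Reactants: 11 7α-[(tributylstannyl)methoxy]-3β-(tert-butyldimethylsilyloxy)-11-nor-drim-8-ene
Product: 13 3β-(tert-butyldimethylsilyloxy)-9βH-drim-7-en-11-ol, via lithiomethyl ether 12 (not isolated)
Conditions: n-BuLi, THF, −78 °C; H2O quench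
Reagents that add atoms: n-butyllithium, [Li]CCCC (lithium is carried only by intermediate 12)
Why: In the Still–Wittig rearrangement, tin–lithium exchange gives the α-alkoxymethyl carbanion, which undergoes a suprafacial [2,3]-sigmatropic shift from the pseudo-axial 7α-oxygen to C9, so C11 arrives on the α face (9β-H) and the alkene moves to C7=C8.

Step 10
Reactants: 13 3β-(tert-butyldimethylsilyloxy)-9βH-drim-7-en-11-ol; 14 isofraxidin
Product: 15 7-O-[3β-(tert-butyldimethylsilyloxy)-9βH-drim-7-en-11-yl]isofraxidin
Conditions: PPh3, DIAD, THF, 0 °C → rt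
Reagents that add atoms: none
Why: In this Mitsunobu etherification the primary C11 alcohol is activated as its alkoxyphosphonium salt and displaced by the acidic coumarin phenoxide in an SN2 step at a non-stereogenic, homoallylic carbon, so neither C9 nor the alkene is affected.

Step 11
Reactants: 15 7-O-[3β-(tert-butyldimethylsilyloxy)-9βH-drim-7-en-11-yl]isofraxidin
Product: 16 7-O-(3β-hydroxy-9βH-drim-7-en-11-yl)isofraxidin
Conditions: HF·pyridine, THF, 0 °C → rt
Reagents that add atoms: none
Why: Fluoride-driven desilylation under acidic conditions cleaves the Si–O bond with retention at C3 and, unlike basic fluoride sources, leaves the coumarin lactone, the aryl ether and the trisubstituted alkene untouched.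

Step 12
Reactants: 16 7-O-(3β-hydroxy-9βH-drim-7-en-11-yl)isofraxidin
Product: 17 7-O-(3β-acetoxy-9βH-drim-7-en-11-yl)isofraxidin (target)
Conditions: Ac2O, pyridine, DMAP (cat.), CH2Cl2, rt
Reagents that add atoms: acetic anhydride, CC(=O)OC(C)=O
Why: DMAP-catalysed O-acylation of the equatorial 3β-alcohol proceeds with retention at C3 and touches no other group.

**Compound list**

1 | (R)-(−)-carvone, (5R)-2-methyl-5-(prop-1-en-2-yl)cyclohex-2-en-1-one | O=C1C(C)=CC[C@@H](C(C)=C)C1 | starting material
2 | (5R,6S)-6-methylcarvone, (5R,6S)-2,6-dimethyl-5-(prop-1-en-2-yl)cyclohex-2-en-1-one | O=C1C(C)=CC[C@@H](C(C)=C)[C@@H]1C | intermediate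
3 | allyl bromide, 3-bromoprop-1-ene | C=CCBr | starting material
4 | (5S,6S)-2,6-dimethyl-6-(prop-2-en-1-yl)-5-(prop-1-en-2-yl)cyclohex-2-en-1-one (allyl trans to isopropenyl) | O=C1C(C)=CC[C@@H](C(C)=C)[C@]1(C)CC=C | intermediate
5 | 3-[(1S,6S)-1,3-dimethyl-2-oxo-6-(prop-1-en-2-yl)cyclohex-3-en-1-yl]propanal (oxopropyl chain trans to isopropenyl) | O=C1C(C)=CC[C@@H](C(C)=C)[C@]1(C)CCC=O | intermediate
6 | 3β-hydroxy-11-nor-drim-7-en-9-one (5α-H, 10β-methyl, trans-decalin) | O=C1C(C)=CC[C@H]2C(C)(C)[C@@H](O)CC[C@]12C | intermediate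
7 | 3β-(tert-butyldimethylsilyloxy)-11-nor-drim-7-en-9-one | O=C1C(C)=CC[C@H]2C(C)(C)[C@@H](O[Si](C)(C)C(C)(C)C)CC[C@]12C | intermediate
8 | 7α,8α-epoxy-3β-(tert-butyldimethylsilyloxy)-11-nor-driman-9-one (8β-methyl) | O=C1[C@]2(C)O[C@@H]2C[C@H]3C(C)(C)[C@@H](O[Si](C)(C)C(C)(C)C)CC[C@]13C | intermediate
9 | C9 hydrazone of 8 (C=N geometry not defined; not isolated) | NN=C1[C@]2(C)O[C@@H]2C[C@H]3C(C)(C)[C@@H](O[Si](C)(C)C(C)(C)C)CC[C@]13C | intermediate
10 | 3β-(tert-butyldimethylsilyloxy)-11-nor-drim-8-en-7α-ol | C1=C(C)[C@H](O)C[C@H]2C(C)(C)[C@@H](O[Si](C)(C)C(C)(C)C)CC[C@]12C | intermediate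
11 | 7α-[(tributylstannyl)methoxy]-3β-(tert-butyldimethylsilyloxy)-11-nor-drim-8-ene | C1=C(C)[C@H](OC[Sn](CCCC)(CCCC)CCCC)C[C@H]2C(C)(C)[C@@H](O[Si](C)(C)C(C)(C)C)CC[C@]12C | intermediate
12 | 7α-(lithiomethoxy)-3β-(tert-butyldimethylsilyloxy)-11-nor-drim-8-ene (not isolated) | C1=C(C)[C@H](OC[Li])C[C@H]2C(C)(C)[C@@H](O[Si](C)(C)C(C)(C)C)CC[C@]12C | intermediate
13 | 3β-(tert-butyldimethylsilyloxy)-9βH-drim-7-en-11-ol (CH2OH on the α face, 9-epi-drimenol skeleton) | OC[C@@H]1C(C)=CC[C@H]2C(C)(C)[C@@H](O[Si](C)(C)C(C)(C)C)CC[C@]12C | intermediate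
14 | isofraxidin, 7-hydroxy-6,8-dimethoxy-2H-chromen-2-one | COc1cc2ccc(=O)oc2c(OC)c1O | starting material
15 | 7-O-[3β-(tert-butyldimethylsilyloxy)-9βH-drim-7-en-11-yl]isofraxidin | COc1cc2ccc(=O)oc2c(OC)c1OC[C@@H]1C(C)=CC[C@H]2C(C)(C)[C@@H](O[Si](C)(C)C(C)(C)C)CC[C@]12C | intermediate
16 | 7-O-(3β-hydroxy-9βH-drim-7-en-11-yl)isofraxidin | COc1cc2ccc(=O)oc2c(OC)c1OC[C@@H]1C(C)=CC[C@H]2C(C)(C)[C@@H](O)CC[C@]12C | intermediate
17 | 7-{[(1R,4aR,6S,8aS)-6-acetoxy-2,5,5,8a-tetramethyl-1,4,4a,5,6,7,8,8a-octahydronaphthalen-1-yl]methoxy}-6,8-dimethoxy-2H-chromen-2-one (3β-acetoxy, 5α-H, 9β-H, 10β-methyl) | COc1cc2ccc(=O)oc2c(OC)c1OC[C@@H]1C(C)=CC[C@H]2C(C)(C)[C@@H](OC(C)=O)CC[C@]12C | target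

**Count**

Total: 12 steps. Longest linear sequence: 12 steps, from (R)-carvone 1 to 17; allyl bromide 3 and isofraxidin 14 enter as purchased materials.

**Steps most likely to fail**

Step 4 (key step). The C4 radical may be reduced before it closes, the cyclic alkoxy radical may reopen by β-scission, or the two faces of the aldehyde may be poorly distinguished at C3. The fallback sets out from 5 and returns at 6, and it separates ring closure from the C3 configuration. The aldehyde is converted with I2 and aqueous NH3 in THF into 3-[(1S,6S)-1,3-dimethyl-2-oxo-6-(prop-1-en-2-yl)cyclohex-3-en-1-yl]propanenitrile F1. The same iron-hydride conditions then close ring A onto the nitrile carbon (HAT-initiated alkene–nitrile cyclization, whose iminyl radical does not readily reopen) to give 3-imino-11-nor-drim-7-en-9-one F2. This is hydrolysed on acidic work-up to 11-nor-drim-7-ene-3,9-dione F3. NaBH4 in MeOH/CH2Cl2 at −78 °C should then reduce the saturated C3 ketone in preference to the hindered, conjugated C9 ketone, with axial hydride delivery giving the equatorial 3β-alcohol 6.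

Step 7. Condensation of hydrazine with the C9 carbonyl, which lies between the quaternary C10 and the fully substituted epoxide carbon C8, may be slow enough for epoxide opening by hydrazine or methanol to compete. The fallback sets out from 8 and returns at 10. NaBH4 in MeOH/THF reduces the ketone to 7α,8α-epoxy-3β-(tert-butyldimethylsilyloxy)-11-nor-driman-9-ol F4 (either C9 epimer serves). Phenyl chlorothionoformate, pyridine and DMAP convert it into the O-phenyl thionocarbonate of that alcohol F5. Bu3SnH and AIBN in toluene at 90 °C then generate the C9 radical (Barton–McCombie-type initiation), which opens the neighbouring epoxide C8–O bond to the C7 alkoxy radical; hydrogen abstraction gives 10 with the C7–O bond untouched.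

Step 9. The α-alkoxy carbanion has to bond to C9 beside the quaternary C10, so a [1,2]-shift or plain protonation to the methyl ether may outrun the [2,3]-shift. The fallback sets out from 10 and returns at 13, replacing the sigmatropic transfer by a substrate-controlled conjugate addition. MnO2 oxidation gives 3β-(tert-butyldimethylsilyloxy)-11-nor-drim-8-en-7-one F6. Copper-catalysed conjugate addition of (isopropoxydimethylsilyl)methylmagnesium chloride to C9 should occur axially and anti to the C10 methyl, on the α face. Trapping the C7 enolate with N-(5-chloropyridin-2-yl)triflimide gives 11-[isopropoxy(dimethyl)silyl]-3β-(tert-butyldimethylsilyloxy)-9βH-drim-7-en-7-yl trifluoromethanesulfonate F7. Palladium-catalysed formate reduction (Pd(OAc)2, PPh3, Bu3N, HCO2H, DMF) removes the triflate to give 11-[isopropoxy(dimethyl)silyl]-3β-(tert-butyldimethylsilyloxy)-9βH-drim-7-ene F8. Tamao–Fleming oxidation (H2O2, KF, KHCO3, THF/MeOH) then gives 13.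

**Further compounds**

F1 | step 4 | 3-[(1S,6S)-1,3-dimethyl-2-oxo-6-(prop-1-en-2-yl)cyclohex-3-en-1-yl]propanenitrile | O=C1C(C)=CC[C@@H](C(C)=C)[C@]1(C)CCC#N
F2 | step 4 | 3-imino-11-nor-drim-7-en-9-one | O=C1C(C)=CC[C@H]2C(C)(C)C(=N)CC[C@]12C
F3 | step 4 | 11-nor-drim-7-ene-3,9-dione | O=C1C(C)=CC[C@H]2C(C)(C)C(=O)CC[C@]12C
F4 | step 7 | 7α,8α-epoxy-3β-(tert-butyldimethylsilyloxy)-11-nor-driman-9-ol (C9 configuration not defined) | OC1[C@]2(C)O[C@@H]2C[C@H]3C(C)(C)[C@@H](O[Si](C)(C)C(C)(C)C)CC[C@]13C
F5 | step 7 | O-phenyl thionocarbonate of F4 | S=C(Oc1ccccc1)OC1[C@]2(C)O[C@@H]2C[C@H]3C(C)(C)[C@@H](O[Si](C)(C)C(C)(C)C)CC[C@]13C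
F6 | step 9 | 3β-(tert-butyldimethylsilyloxy)-11-nor-drim-8-en-7-one | C1=C(C)C(=O)C[C@H]2C(C)(C)[C@@H](O[Si](C)(C)C(C)(C)C)CC[C@]12C
F7 | step 9 | 11-[isopropoxy(dimethyl)silyl]-3β-(tert-butyldimethylsilyloxy)-9βH-drim-7-en-7-yl trifluoromethanesulfonate | CC(C)O[Si](C)(C)C[C@@H]1C(C)=C(OS(=O)(=O)C(F)(F)F)C[C@H]2C(C)(C)[C@@H](O[Si](C)(C)C(C)(C)C)CC[C@]12C
F8 | step 9 | 11-[isopropoxy(dimethyl)silyl]-3β-(tert-butyldimethylsilyloxy)-9βH-drim-7-ene | CC(C)O[Si](C)(C)C[C@@H]1C(C)=CC[C@H]2C(C)(C)[C@@H](O[Si](C)(C)C(C)(C)C)CC[C@]12C
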